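## The problem

Compound 26 links three guaiacyl-type arenes through two separate stereochemical units. The first is a 2,3-dihydrobenzofuran (aromatic ring A fused to the oxygen heterocycle ring B) with an aryl group on C2 and a hydroxymethyl group on C3 in a trans (2S,3R) relationship. The second, on C5 of ring A, is a 1,2-diarylpropane-1,3-diol chain (C1', C2', C3') with a syn (1'S,2'R) pair of stereocentres. Ring A insulates the two pairs from each other, so neither can direct the other and each needs its own source of absolute configuration. Within ring B, C2 can govern C3, because C3 is epimerisable at the ester oxidation level and trans is the more stable arrangement; in the chain, C1' and C2' are best made together in the one C–C bond that joins them. Both benzylic C–O bonds (C2–O1 and C1'–OH) lie para to an oxygen substituent and ionise under acid, a free 4-hydroxyphenyl group on C2 can expel O1 through a quinone methide under base, and hydrogenolysis would cut the same bonds. The phenols therefore stay masked to the last step, under groups that leave at near-neutral pH. The feature that gives a short entry to ring B is that C2 bears only a hydrogen, O1 and the guaiacyl ring, so it is the methylene carbon of an aryl benzyl ether in which one hydrogen has been replaced by C3. A carbene on C3, held on C3a ortho to the ether oxygen on C7a, sits in a 1,5 relationship to that C–H bond; insertion makes C2–C3, closes ring B and converts a prochiral methylene into the C2 stereocentre in one catalytic step.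

## Retrosynthesis

**Unmasking and the chain.** Target 26 is the fluoride-deprotection product of trisilyl ether 25, in which both phenols carry triisopropylsilyl groups and the C3 hydroxymethyl group a tert-butyldimethylsilyl group. Diol 25 is the reduction product of imide 24, whose acyl carbon becomes C3'. Cutting C1'–C2' of 24 gives aldehyde 16 and the arylacetyl imide 22, used as its boron enolate 23.
- This cut is preferred to cutting C5–C1' (aryl metal plus a chiral 2-arylpropanal), which would leave C1' to substrate control next to an epimerisable centre.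
- The aldol sets both chain centres at once, under control of the auxiliary, and divides the molecule into a two-carbon arylacetyl unit and a dihydrobenzofuran aldehyde.
- The forward reaction must be syn-selective and must override the remote ring-B centres.

**Adjusting C5 and C3.** Aldehyde 16 comes from bromide 14 through aryllithium 15. Silyl ether 14 comes from alcohol 13, and 13 from the trans ester 12. No skeletal bond is cut. The bromide is chosen as the latent formyl group because it is inert to the diazo and carbenoid chemistry and comes with the commercial arene. A formyl or acetal group carried from the start would meet a Grignard reagent and a carbenoid on the way.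

**C3 configuration.** Trans ester 12 is the C3 epimer of cis ester 11. Only base is needed, and C2 keeps the absolute configuration.

**Ring B (the key cut).** Breaking C2–C3 of 11 gives the achiral aryldiazoacetate 10. Cutting O1–C2 instead would need a stereodefined benzylic electrophile on an electron-rich ring, which would ionise. Cutting C3–C3a would need a preformed chiral heterocycle. The C2–C3 cut removes the ring and both stereocentres in one step. The forward insertion must select one of two enantiotopic hydrogens.

**The diazo ester.** Diazo compound 10 comes from α-keto ester 8 through its tosylhydrazone 9. Keto ester 8 is cut at C3–C3a to the aryl Grignard reagent 7, made from iodide 6, and an oxalate unit. The neighbouring option, one-carbon homologation of a salicylaldehyde to the arylacetate followed by diazo transfer, costs about four operations, one of them an acidic enol ether hydrolysis that the 4-siloxybenzyl ether would not tolerate. The iodide route takes two operations from 6 and exploits the rate difference between C–I and C–Br in the metal exchange.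

**The ether.** Cutting O1–CH2 of 6 gives iodophenol 5 and benzylic alcohol 3. Phenol 5 is the iodination product of commercial 4; alcohol 3 comes from vanillin 1 through aldehyde 2. The ether must be formed without strong base or acid, which suggests a redox condensation.

**The enolate partner.** Imide 22 is cut at the N–acyl bond to acid 19 (activated as mixed anhydride 21) and the commercial auxiliary 20. Acid 19 comes from homovanillic acid 17 through the bis-silyl compound 18.

## Roads not taken

**Alternative 1: ring A built last by pyrone cycloaddition.**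
- Cut: ring A at C3a–C4 and C7–C7a. The trans lactone A2 already holds O1, C2, C3 and both substituents.
- Forward step: A2 is converted into its trimethylsilyl ketene acetal A3, which adds in a [4+2] sense to the electron-poor pyrone A4. Loss of CO2 from the bridged adduct and of Me3SiOH from the dihydroarene would give benzofuran ester A1.
- Merits: the polarised partners fix the positions of all ring-A substituents, the trans relationship is settled in A2 before the arene exists, and C5 arrives as an ester.
- Weak points: A2 is itself a chiral target needing its own asymmetric synthesis, and A4 is not a catalogue compound. The aromatisation must expel the silyloxy group and keep O1 although both sit on the same carbon (C7a); loss of O1 would open ring B. The CO2 extrusion needs heat while the C2–O1 bond is benzylic to an electron-rich ring.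
- Comparison: this road is better in two respects. It has no kinetic cis isomer to correct, and it needs no halogen–lithium exchange at C5. The chosen plan sets against this that ring A is bought rather than built, that ring B and C2 are created catalytically from an achiral precursor, and that no step depends on which of two oxygen leaving groups departs.

**Alternative 2: (4+1) annulation with a chiral sulfonium ylide.**
- Cut: ring B at C2–C3 and O1–C2.
- Forward step: the benzylic ylide from the C2-symmetric thiolanium salt A7, taken as the enantiomer that delivers the (2S,3R) product, adds to the alkene carbon next to the arene in nitrovinylphenol A6. The phenoxide then displaces the sulfide from the ylide carbon (5-exo-tet) to give the trans nitromethyl compound A5.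
- Merits: A6 is one condensation away from a commercial salicylaldehyde, two ring bonds form in one flask, the trans isomer is formed directly, the sulfide is recoverable, and no diazo compound or rhodium is needed.
- Weak points: enantiocontrol depends on a betaine that can form reversibly, and it is far less secure for nitroalkenes than for carbonyl epoxidation. A7 places a cationic leaving group on a 4-siloxybenzyl carbon, which ionises readily under basic ylide-forming conditions. C3 emerges as CH2NO2, so a Nef reaction and a reduction are needed; these pass through an epimerisable aldehyde under conditions that threaten C2–O1 and the silyl ether.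
- Comparison: this road is shorter to ring B, a real advantage. The chosen plan sets against it a C3 substituent at the ester level, reduced by hydride in one step, and an enantio-determining step with close analogy on this ring system.

**Alternative 3: oxidative ring contraction of a flavanone.**
- Cut: C3–C3a, made as a six-membered ring contracts.
- Forward step: the (2S)-flavanone A9 is treated with PhI(OAc)2 (a trivalent iodine oxidant) and H2SO4 in HC(OMe)3. Iodination of the enol ether at C3 triggers a 1,2-shift of the ring-A carbon from the carbonyl carbon to C3, and the former carbonyl carbon ends as the ester of A8.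
- Merits: A8 is the trans ester and maps onto 12 apart from the phenol protecting group, so the epimerisation step would be saved. Flavanones come from robust aldol and oxa-Michael chemistry, enantioselective entries exist, and no diazo compound is handled.
- Weak points: the aryl shift has a competitor, migration of the C2 aryl group to give an isoflavone, which is favoured when that ring is electron-rich as the guaiacyl ring is. This is why A9 carries a pivalate, which must later be exchanged and which hydride reduction of the ester would cleave. Flavanones racemise through the ring-opened chalcone under acid, and the medium is strongly acidic while C2–O1 is benzylic.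
- Comparison: in step count to the trans ester this road is at least as good. The chosen plan sets against it regiochemical certainty (one C–H within reach, no branching migration), neutral conditions at low temperature under which the silyl ether lasts to the end, and a C2 centre that is created in the key step rather than carried through acid.

Key step: step 7

Assumption: the (R)-tert-leucinate catalyst Rh2(R-PTTL)4 is taken to deliver the (2S,3R)-cis ester 11; if this substrate responds with the opposite facial sense, the enantiomeric complex Rh2(S-PTTL)4 is used and nothing else changes.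

## Route

Step 1
Reactants: 1 vanillin (4-hydroxy-3-methoxybenzaldehyde)
Product: 2 3-methoxy-4-(triisopropylsilyloxy)benzaldehyde
Conditions: TIPSCl, imidazole, DMF, rt
Reagents that add atoms: triisopropylsilyl chloride, CC(C)[Si](Cl)(C(C)C)C(C)C
Why: Imidazole-promoted O-silylation of a phenol; the triisopropylsilyl ether is chosen because it should withstand the hydride, Grignard, alkyllithium and catalytic methoxide steps ahead and leave with fluoride at the end.

Step 2
Reactants: 2 3-methoxy-4-(triisopropylsilyloxy)benzaldehyde
Product: 3 [3-methoxy-4-(triisopropylsilyloxy)phenyl]methanol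
Conditions: NaBH4, MeOH/THF, 0 °C
Reagents that add atoms: none
Why: Borohydride reduction of an aryl aldehyde to the benzylic alcohol; the aryl silyl ether should survive the short exposure at 0 °C.

Step 3
Reactants: 4 4-bromo-2-methoxyphenol
Product: 5 4-bromo-2-iodo-6-methoxyphenol
Conditions: I2, NaHCO3, THF/H2O, 0 °C → rt
Reagents that add atoms: iodine, II
Why: Electrophilic aromatic iodination of a phenol under weakly basic conditions; with the para position blocked by bromine, the phenoxide directs iodine to its one free ortho position, the future C3a.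

Step 4
Reactants: 5 4-bromo-2-iodo-6-methoxyphenol, 3 [3-methoxy-4-(triisopropylsilyloxy)phenyl]methanol
Product: 6 5-bromo-1-iodo-3-methoxy-2-{[3-methoxy-4-(triisopropylsilyloxy)phenyl]methoxy}benzene
Conditions: PPh3, DIAD, THF, 0 °C → rt
Reagents that add atoms: none
Why: Mitsunobu etherification of an acidic dihalophenol with a primary benzylic alcohol; the neutral redox condensation avoids both carbonate bases, which can strip aryl silyl ethers, and the ionisable 4-siloxybenzyl bromide.

Step 5
Reactants: 6 5-bromo-1-iodo-3-methoxy-2-{[3-methoxy-4-(triisopropylsilyloxy)phenyl]methoxy}benzene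
Product: 8 methyl 2-{5-bromo-3-methoxy-2-[3-methoxy-4-(triisopropylsilyloxy)benzyloxy]phenyl}-2-oxoacetate, via arylmagnesium chloride 7 (not isolated)
Conditions: iPrMgCl·LiCl, THF, −40 °C; then added to (CO2Me)2 (3 equiv), THF, −78 °C
Reagents that add atoms: dimethyl oxalate, COC(=O)C(=O)OC
Why: Iodine–magnesium exchange followed by acylation of the aryl Grignard reagent with an oxalate diester; exchange at C–I is much faster than at C–Br at −40 °C, and inverse addition to excess oxalate at −78 °C should stop at the α-keto ester because the tetrahedral adduct persists until the quench.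

Step 6
Reactants: 8 methyl 2-{5-bromo-3-methoxy-2-[3-methoxy-4-(triisopropylsilyloxy)benzyloxy]phenyl}-2-oxoacetate
Product: 10 methyl 2-{5-bromo-3-methoxy-2-[3-methoxy-4-(triisopropylsilyloxy)benzyloxy]phenyl}-2-diazoacetate, via tosylhydrazone 9 (not isolated)
Conditions: TsNHNH2, MeOH/THF, 60 °C; evaporate; then DBU, CH2Cl2, 0 °C → rt
Reagents that add atoms: p-toluenesulfonyl hydrazide, Cc1ccc(S(=O)(=O)NN)cc1
Why: Condensation of the ketone carbonyl with the sulfonyl hydrazide, then Bamford–Stevens-type loss of sulfinate from the α-keto ester tosylhydrazone under amine base, the standard acid-free entry to aryldiazoacetates.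

Step 7
Reactants: 10 methyl 2-{5-bromo-3-methoxy-2-[3-methoxy-4-(triisopropylsilyloxy)benzyloxy]phenyl}-2-diazoacetate
Product: 11 methyl (2S,3R)-5-bromo-7-methoxy-2-[3-methoxy-4-(triisopropylsilyloxy)phenyl]-2,3-dihydrobenzofuran-3-carboxylate (the cis ester)
Conditions: Rh2(R-PTTL)4 (1 mol%), toluene, −78 → −60 °C, slow addition of 10
Reagents that add atoms: none
Why: The dirhodium tetrakis[N-phthaloyl-(R)-tert-leucinate] complex (divalent rhodium) attacks the diazo carbon, N2 leaves and a donor/acceptor rhodium carbenoid forms at C3. In one concerted, asynchronous three-centre event the carbenoid carbon takes up a benzylic ether hydrogen with hydride character while the C2–C3 bond forms; the closest known reaction type is the enantioselective intramolecular C–H insertion of aryldiazoacetates into benzylic ether C–H bonds under chiral dirhodium tetracarboxylates. Ring B (O1, C2, C3, C3a, C7a) closes by this 1,5-insertion, a five-membered closure through a hydrogen-bridged six-membered transition state made possible by the ortho relationship of the carbenoid and the benzyloxy group on ring A. C2 is set by the chiral carboxylate ligands, which choose between the two enantiotopic benzylic hydrogens (catalyst control). C3 is set relative to C2 in the same transition state, which should place the ester and the aryl group cis under kinetic control; this centre is corrected in step 8. The step needs chemoselectivity for this C–H bond over carbene dimerisation, addition to the arenes and ylide formation at oxygen. That is secured by the fact that only one sp3 C–H bond lies within reach and is activated by both O1 and the para-siloxyaryl ring, by the tempered reactivity of a donor/acceptor carbenoid, and by low temperature with slow addition. The bromide, the methoxy groups and the silyl ether are spectators.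

Step 8
Reactants: 11 methyl (2S,3R)-5-bromo-7-methoxy-2-[3-methoxy-4-(triisopropylsilyloxy)phenyl]-2,3-dihydrobenzofuran-3-carboxylate
Product: 12 methyl (2S,3S)-5-bromo-7-methoxy-2-[3-methoxy-4-(triisopropylsilyloxy)phenyl]-2,3-dihydrobenzofuran-3-carboxylate (the trans ester)
Conditions: NaOMe (0.3 equiv), MeOH/THF, 0 °C → rt
Reagents that add atoms: none
Why: Base-mediated epimerisation through the ester enolate to the more stable trans isomer; C2 is not acidic and should keep its configuration, and expulsion of O1 from the ring-held enolate is disfavoured because the C2–O1 bond lies near the nodal plane of the enolate.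

Step 9
Reactants: 12 methyl (2S,3S)-5-bromo-7-methoxy-2-[3-methoxy-4-(triisopropylsilyloxy)phenyl]-2,3-dihydrobenzofuran-3-carboxylate
Product: 13 {(2S,3R)-5-bromo-7-methoxy-2-[3-methoxy-4-(triisopropylsilyloxy)phenyl]-2,3-dihydrobenzofuran-3-yl}methanol
Conditions: LiAlH4, THF, −20 → 0 °C
Reagents that add atoms: none
Why: Hydride reduction of the ester to the primary alcohol; hydride addition is faster than enolisation, so C3 should be retained (the descriptor changes only through the priority rules), and the aryl bromide and silyl ether are inert at this temperature.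

Step 10
Reactants: 13 {(2S,3R)-5-bromo-7-methoxy-2-[3-methoxy-4-(triisopropylsilyloxy)phenyl]-2,3-dihydrobenzofuran-3-yl}methanol
Product: 14 (2S,3R)-5-bromo-3-[(tert-butyldimethylsilyloxy)methyl]-7-methoxy-2-[3-methoxy-4-(triisopropylsilyloxy)phenyl]-2,3-dihydrobenzofuran
Conditions: TBSCl, imidazole, DMF, rt
Reagents that add atoms: tert-butyldimethylsilyl chloride, CC(C)(C)[Si](C)(C)Cl
Why: Imidazole-promoted silylation of a primary alcohol, needed so that no acidic proton meets the aryllithium or the boron enolate; it is removed with the phenol silyl groups in the last step.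

Step 11
Reactants: 14 (2S,3R)-5-bromo-3-[(tert-butyldimethylsilyloxy)methyl]-7-methoxy-2-[3-methoxy-4-(triisopropylsilyloxy)phenyl]-2,3-dihydrobenzofuran
Product: 16 (2S,3R)-3-[(tert-butyldimethylsilyloxy)methyl]-7-methoxy-2-[3-methoxy-4-(triisopropylsilyloxy)phenyl]-2,3-dihydrobenzofuran-5-carbaldehyde, via aryllithium 15 (not isolated)
Conditions: n-BuLi, THF, −78 °C; then DMF, −78 → 0 °C; aq. NH4Cl
Reagents that add atoms: N,N-dimethylformamide, CN(C)C=O
Why: Bromine–lithium exchange followed by formylation of the aryllithium with a formamide; at −78 °C exchange should outrun deprotonation at C2, and the aldehyde appears only on aqueous work-up.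

Step 12
Reactants: 17 homovanillic acid (4-hydroxy-3-methoxyphenylacetic acid)
Product: 19 2-[3-methoxy-4-(triisopropylsilyloxy)phenyl]acetic acid, via silyl ester 18 (not isolated)
Conditions: TIPSCl (2.3 equiv), imidazole, DMF, rt; then K2CO3, MeOH/THF/H2O, rt; aq. citric acid
Reagents that add atoms: triisopropylsilyl chloride, CC(C)[Si](Cl)(C(C)C)C(C)C
Why: Exhaustive silylation followed by selective solvolysis of the much more labile silyl ester, the usual way to protect a phenol in the presence of a carboxylic acid.

Step 13
Reactants: 19 2-[3-methoxy-4-(triisopropylsilyloxy)phenyl]acetic acid, 20 (S)-4-benzyl-1,3-oxazolidin-2-one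
Product: 22 (S)-4-benzyl-3-{2-[3-methoxy-4-(triisopropylsilyloxy)phenyl]acetyl}-1,3-oxazolidin-2-one, via mixed pivalic anhydride 21 (not isolated)
Conditions: PivCl, Et3N, THF, −20 °C; then LiCl, 20, −20 °C → rt
Reagents that add atoms: none
Why: N-Acylation of the oxazolidinone through the mixed pivalic anhydride with LiCl activation; the hindered pivaloyl carbonyl steers attack to the arylacetyl carbonyl, and no strong base touches the acidic arylacetyl position.

Step 14
Reactants: 22 (S)-4-benzyl-3-{2-[3-methoxy-4-(triisopropylsilyloxy)phenyl]acetyl}-1,3-oxazolidin-2-one, 16 (2S,3R)-3-[(tert-butyldimethylsilyloxy)methyl]-7-methoxy-2-[3-methoxy-4-(triisopropylsilyloxy)phenyl]-2,3-dihydrobenzofuran-5-carbaldehyde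
Product: 24 (S)-4-benzyl-3-[(2S,3S)-3-{(2S,3R)-3-[(tert-butyldimethylsilyloxy)methyl]-7-methoxy-2-[3-methoxy-4-(triisopropylsilyloxy)phenyl]-2,3-dihydrobenzofuran-5-yl}-3-hydroxy-2-[3-methoxy-4-(triisopropylsilyloxy)phenyl]propanoyl]-1,3-oxazolidin-2-one, via Z-boron enolate 23 (not isolated)
Conditions: Bu2BOTf, iPr2NEt, CH2Cl2, −78 → 0 °C; then 16, −78 → 0 °C; pH 7 buffer, MeOH, H2O2, 0 °C
Reagents that add atoms: none
Why: Evans syn-aldol reaction: soft enolisation gives the Z-boron enolate, which adds through a closed chair transition state with the auxiliary carbonyl turned away and the benzyl group blocking one enolate face; this sets C2' and C1' together as the syn (2S,3S) adduct, and reagent control should override the remote ring-B centres of 16.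

Step 15
Reactants: 24 the aldol adduct of step 14
Product: 25 (1S,2R)-1-{(2S,3R)-3-[(tert-butyldimethylsilyloxy)methyl]-7-methoxy-2-[3-methoxy-4-(triisopropylsilyloxy)phenyl]-2,3-dihydrobenzofuran-5-yl}-2-[3-methoxy-4-(triisopropylsilyloxy)phenyl]propane-1,3-diol
Conditions: LiBH4, MeOH (1.5 equiv), THF, 0 °C
Reagents that add atoms: none
Why: Reductive cleavage of the N-acyl oxazolidinone to the primary alcohol with release of auxiliary 20; hydride delivery at 0 °C should be faster than retro-aldol or enolisation, so both chain centres are kept (descriptors change only through the priority rules).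

Step 16
Reactants: 25 the trisilyl ether diol of step 15
Product: 26 (1S,2R)-1-[(2S,3R)-2-(4-hydroxy-3-methoxyphenyl)-3-(hydroxymethyl)-7-methoxy-2,3-dihydrobenzofuran-5-yl]-2-(4-hydroxy-3-methoxyphenyl)propane-1,3-diol
Conditions: TBAF, AcOH, THF, 0 °C → rt
Reagents that add atoms: none
Why: Fluoride-mediated cleavage of the two aryl triisopropylsilyl ethers and the primary tert-butyldimethylsilyl ether in one operation; acetic acid keeps the liberated phenols protonated so that neither quinone methide opening of ring B nor ionisation at C1' should occur.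

## Compound list

1 | vanillin (4-hydroxy-3-methoxybenzaldehyde) | COc1cc(C=O)ccc1O | starting material
2 | 3-methoxy-4-(triisopropylsilyloxy)benzaldehyde | COc1cc(C=O)ccc1O[Si](C(C)C)(C(C)C)C(C)C | intermediate
3 | [3-methoxy-4-(triisopropylsilyloxy)phenyl]methanol | COc1cc(CO)ccc1O[Si](C(C)C)(C(C)C)C(C)C | intermediate
4 | 4-bromo-2-methoxyphenol | COc1cc(Br)ccc1O | starting material
5 | 4-bromo-2-iodo-6-methoxyphenol | COc1cc(Br)cc(I)c1O | intermediate
6 | 5-bromo-1-iodo-3-methoxy-2-{[3-methoxy-4-(triisopropylsilyloxy)phenyl]methoxy}benzene | COc1cc(Br)cc(I)c1OCc1ccc(O[Si](C(C)C)(C(C)C)C(C)C)c(OC)c1 | intermediate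
7 | {5-bromo-3-methoxy-2-[3-methoxy-4-(triisopropylsilyloxy)benzyloxy]phenyl}magnesium chloride | COc1cc(Br)cc([Mg]Cl)c1OCc1ccc(O[Si](C(C)C)(C(C)C)C(C)C)c(OC)c1 | intermediate
8 | methyl 2-{5-bromo-3-methoxy-2-[3-methoxy-4-(triisopropylsilyloxy)benzyloxy]phenyl}-2-oxoacetate | COC(=O)C(=O)c1cc(Br)cc(OC)c1OCc1ccc(O[Si](C(C)C)(C(C)C)C(C)C)c(OC)c1 | intermediate
9 | N-tosylhydrazone of 8 (E/Z mixture) | COC(=O)C(=NNS(=O)(=O)c1ccc(C)cc1)c1cc(Br)cc(OC)c1OCc1ccc(O[Si](C(C)C)(C(C)C)C(C)C)c(OC)c1 | intermediate
10 | methyl 2-{5-bromo-3-methoxy-2-[3-methoxy-4-(triisopropylsilyloxy)benzyloxy]phenyl}-2-diazoacetate | COC(=O)C(=[N+]=[N-])c1cc(Br)cc(OC)c1OCc1ccc(O[Si](C(C)C)(C(C)C)C(C)C)c(OC)c1 | intermediate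
11 | methyl (2S,3R)-5-bromo-7-methoxy-2-[3-methoxy-4-(triisopropylsilyloxy)phenyl]-2,3-dihydrobenzofuran-3-carboxylate (cis) | COc1cc([C@H]2Oc3c(OC)cc(Br)cc3[C@H]2C(=O)OC)ccc1O[Si](C(C)C)(C(C)C)C(C)C | intermediate
12 | methyl (2S,3S)-5-bromo-7-methoxy-2-[3-methoxy-4-(triisopropylsilyloxy)phenyl]-2,3-dihydrobenzofuran-3-carboxylate (trans) | COc1cc([C@H]2Oc3c(OC)cc(Br)cc3[C@@H]2C(=O)OC)ccc1O[Si](C(C)C)(C(C)C)C(C)C | intermediate
13 | {(2S,3R)-5-bromo-7-methoxy-2-[3-methoxy-4-(triisopropylsilyloxy)phenyl]-2,3-dihydrobenzofuran-3-yl}methanol (trans) | COc1cc([C@H]2Oc3c(OC)cc(Br)cc3[C@@H]2CO)ccc1O[Si](C(C)C)(C(C)C)C(C)C | intermediate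
14 | (2S,3R)-5-bromo-3-[(tert-butyldimethylsilyloxy)methyl]-7-methoxy-2-[3-methoxy-4-(triisopropylsilyloxy)phenyl]-2,3-dihydrobenzofuran | COc1cc([C@H]2Oc3c(OC)cc(Br)cc3[C@@H]2CO[Si](C)(C)C(C)(C)C)ccc1O[Si](C(C)C)(C(C)C)C(C)C | intermediate
15 | 5-lithio derivative of 14 (lithium in place of bromine) | COc1cc([C@H]2Oc3c(OC)cc([Li])cc3[C@@H]2CO[Si](C)(C)C(C)(C)C)ccc1O[Si](C(C)C)(C(C)C)C(C)C | intermediate
16 | (2S,3R)-3-[(tert-butyldimethylsilyloxy)methyl]-7-methoxy-2-[3-methoxy-4-(triisopropylsilyloxy)phenyl]-2,3-dihydrobenzofuran-5-carbaldehyde | COc1cc([C@H]2Oc3c(OC)cc(C=O)cc3[C@@H]2CO[Si](C)(C)C(C)(C)C)ccc1O[Si](C(C)C)(C(C)C)C(C)C | intermediate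
17 | homovanillic acid (4-hydroxy-3-methoxyphenylacetic acid) | COc1cc(CC(=O)O)ccc1O | starting material
18 | triisopropylsilyl 2-[3-methoxy-4-(triisopropylsilyloxy)phenyl]acetate | COc1cc(CC(=O)O[Si](C(C)C)(C(C)C)C(C)C)ccc1O[Si](C(C)C)(C(C)C)C(C)C | intermediate
19 | 2-[3-methoxy-4-(triisopropylsilyloxy)phenyl]acetic acid | COc1cc(CC(=O)O)ccc1O[Si](C(C)C)(C(C)C)C(C)C | intermediate
20 | (S)-4-benzyl-1,3-oxazolidin-2-one | O=C1N[C@@H](Cc2ccccc2)CO1 | starting material
21 | 2-[3-methoxy-4-(triisopropylsilyloxy)phenyl]acetic pivalic anhydride | COc1cc(CC(=O)OC(=O)C(C)(C)C)ccc1O[Si](C(C)C)(C(C)C)C(C)C | intermediate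
22 | (S)-4-benzyl-3-{2-[3-methoxy-4-(triisopropylsilyloxy)phenyl]acetyl}-1,3-oxazolidin-2-one | COc1cc(CC(=O)N2C(=O)OC[C@@H]2Cc2ccccc2)ccc1O[Si](C(C)C)(C(C)C)C(C)C | intermediate
23 | (Z)-dibutylboron enolate of 22 (O–B and aryl cis on the enolate double bond) | CCCCB(CCCC)O/C(=C\c1ccc(O[Si](C(C)C)(C(C)C)C(C)C)c(OC)c1)N1C(=O)OC[C@@H]1Cc1ccccc1 | intermediate
24 | (S)-4-benzyl-3-[(2S,3S)-3-{(2S,3R)-3-[(tert-butyldimethylsilyloxy)methyl]-7-methoxy-2-[3-methoxy-4-(triisopropylsilyloxy)phenyl]-2,3-dihydrobenzofuran-5-yl}-3-hydroxy-2-[3-methoxy-4-(triisopropylsilyloxy)phenyl]propanoyl]-1,3-oxazolidin-2-one | COc1cc([C@H]2Oc3c(OC)cc([C@@H](O)[C@@H](C(=O)N4C(=O)OC[C@@H]4Cc4ccccc4)c4ccc(O[Si](C(C)C)(C(C)C)C(C)C)c(OC)c4)cc3[C@@H]2CO[Si](C)(C)C(C)(C)C)ccc1O[Si](C(C)C)(C(C)C)C(C)C | intermediate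
25 | (1S,2R)-1-{(2S,3R)-3-[(tert-butyldimethylsilyloxy)methyl]-7-methoxy-2-[3-methoxy-4-(triisopropylsilyloxy)phenyl]-2,3-dihydrobenzofuran-5-yl}-2-[3-methoxy-4-(triisopropylsilyloxy)phenyl]propane-1,3-diol | COc1cc([C@H]2Oc3c(OC)cc([C@@H](O)[C@@H](CO)c4ccc(O[Si](C(C)C)(C(C)C)C(C)C)c(OC)c4)cc3[C@@H]2CO[Si](C)(C)C(C)(C)C)ccc1O[Si](C(C)C)(C(C)C)C(C)C | intermediate
26 | (1S,2R)-1-[(2S,3R)-2-(4-hydroxy-3-methoxyphenyl)-3-(hydroxymethyl)-7-methoxy-2,3-dihydrobenzofuran-5-yl]-2-(4-hydroxy-3-methoxyphenyl)propane-1,3-diol | COc1cc([C@H]2Oc3c(OC)cc([C@@H](O)[C@@H](CO)c4ccc(O)c(OC)c4)cc3[C@@H]2CO)ccc1O | target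

## Step count and risks

Total step count: 16.
Longest linear sequence: 13 steps (steps 1, 2, 4 to 11 and 14 to 16, from vanillin 1 to 26).

Least certain steps:

**Step 7 (key step).**
- What may go wrong: incomplete discrimination between the two enantiotopic benzylic hydrogens, because the 7-methoxy group beside the ether oxygen can twist the benzyloxy arm away from the conformation on which the catalyst's selectivity rests. A slow insertion at −78 °C that lets carbene dimerisation compete is the second risk.
- Built-in safeguard: the aldol of step 14 pairs aldehyde 16 with an enantiopure enolate, so a residual minor enantiomer would appear there as a separable diastereomer.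
- Fallback (separation of covalent diastereomers instead of sole reliance on the catalyst): it sets out from scalemic alcohol 13. Esterification with (S)-O-methylmandelic acid (DCC, DMAP, CH2Cl2) would give the (S)-O-methylmandelate of 13 F1 together with the (S)-O-methylmandelate of the enantiomer of 13 F2. The two are separated by crystallisation or chromatography. Reductive cleavage of F1 with LiBH4 in THF/MeOH returns enantiopure 13, where the route is rejoined.

**Step 6.**
- What may go wrong: slow condensation at a ketone flanked by the ortho-benzyloxy group, with acyl hydrazide formation at the ester taking over, or loss of the acid-sensitive 4-siloxybenzyl ether if acid catalysis has to be used.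
- Fallback (the diazo carbon is brought in already diazotised): it sets out from iodide 6. Coupling with methyl diazoacetate under Pd(PPh3)4 (zerovalent palladium), Ag2CO3 and Et3N in toluene at rt would replace iodine directly and arrive at 10. Steps 5 and 6 are bypassed and no new compound is formed.

**Step 8.**
- What may go wrong: cleavage of the aryl silyl ether by methoxide. The free phenoxide could then open ring B through a quinone methide and scramble C2.
- Fallback (epimerisation moved to the aldehyde level, where an amine base suffices): it sets out from 11. LiAlH4 in THF at 0 °C would give the cis alcohol {(2S,3S)-5-bromo-7-methoxy-2-[3-methoxy-4-(triisopropylsilyloxy)phenyl]-2,3-dihydrobenzofuran-3-yl}methanol F3. Dess–Martin periodinane with NaHCO3 in CH2Cl2 would give the cis aldehyde F4. Et3N in CH2Cl2 would equilibrate it to the trans aldehyde F5. NaBH4 in MeOH would then give 13, where the route is rejoined.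

**Step 14.**
- What may go wrong: retro-aldol cleavage or loss of syn selectivity. The arylacetyl imide is unusually acidic, aldehyde 16 is electron-rich and slow to react, and the adduct carries an ionisable benzylic carbinol through an oxidative work-up.
- Fallback (a titanium enolate of a thiazolidinethione, whose adduct is cleaved by borohydride without oxidative work-up): it sets out from acid 19 and aldehyde 16. Coupling of 19 with (S)-4-benzyl-1,3-thiazolidine-2-thione (EDC, DMAP, CH2Cl2) would give the N-acyl thiazolidinethione F6. Enolisation with TiCl4, iPr2NEt and N-methylpyrrolidinone in CH2Cl2, under the non-chelated conditions that lead to the same syn adduct, and addition of 16 would give the aldol adduct F7. NaBH4 in THF/EtOH would displace the auxiliary and give 25, where the route is rejoined.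

## Further compounds

F1 | step 7 | {(2S,3R)-5-bromo-7-methoxy-2-[3-methoxy-4-(triisopropylsilyloxy)phenyl]-2,3-dihydrobenzofuran-3-yl}methyl (S)-2-methoxy-2-phenylacetate | COc1cc([C@H]2Oc3c(OC)cc(Br)cc3[C@@H]2COC(=O)[C@@H](OC)c2ccccc2)ccc1O[Si](C(C)C)(C(C)C)C(C)C
F2 | step 7 | {(2R,3S)-5-bromo-7-methoxy-2-[3-methoxy-4-(triisopropylsilyloxy)phenyl]-2,3-dihydrobenzofuran-3-yl}methyl (S)-2-methoxy-2-phenylacetate | COc1cc([C@@H]2Oc3c(OC)cc(Br)cc3[C@H]2COC(=O)[C@@H](OC)c2ccccc2)ccc1O[Si](C(C)C)(C(C)C)C(C)C
F0 | step 6 | none | none
F3 | step 8 | {(2S,3S)-5-bromo-7-methoxy-2-[3-methoxy-4-(triisopropylsilyloxy)phenyl]-2,3-dihydrobenzofuran-3-yl}methanol (cis) | COc1cc([C@H]2Oc3c(OC)cc(Br)cc3[C@H]2CO)ccc1O[Si](C(C)C)(C(C)C)C(C)C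
F4 | step 8 | (2S,3R)-5-bromo-7-methoxy-2-[3-methoxy-4-(triisopropylsilyloxy)phenyl]-2,3-dihydrobenzofuran-3-carbaldehyde (cis) | COc1cc([C@H]2Oc3c(OC)cc(Br)cc3[C@H]2C=O)ccc1O[Si](C(C)C)(C(C)C)C(C)C
F5 | step 8 | (2S,3S)-5-bromo-7-methoxy-2-[3-methoxy-4-(triisopropylsilyloxy)phenyl]-2,3-dihydrobenzofuran-3-carbaldehyde (trans) | COc1cc([C@H]2Oc3c(OC)cc(Br)cc3[C@@H]2C=O)ccc1O[Si](C(C)C)(C(C)C)C(C)C
F6 | step 14 | (S)-4-benzyl-3-{2-[3-methoxy-4-(triisopropylsilyloxy)phenyl]acetyl}-1,3-thiazolidine-2-thione | COc1cc(CC(=O)N2C(=S)SC[C@@H]2Cc2ccccc2)ccc1O[Si](C(C)C)(C(C)C)C(C)C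
F7 | step 14 | (2S,3S)-1-[(S)-4-benzyl-2-thioxo-1,3-thiazolidin-3-yl]-3-{(2S,3R)-3-[(tert-butyldimethylsilyloxy)methyl]-7-methoxy-2-[3-methoxy-4-(triisopropylsilyloxy)phenyl]-2,3-dihydrobenzofuran-5-yl}-3-hydroxy-2-[3-methoxy-4-(triisopropylsilyloxy)phenyl]propan-1-one | COc1cc([C@H]2Oc3c(OC)cc([C@@H](O)[C@@H](C(=O)N4C(=S)SC[C@@H]4Cc4ccccc4)c4ccc(O[Si](C(C)C)(C(C)C)C(C)C)c(OC)c4)cc3[C@@H]2CO[Si](C)(C)C(C)(C)C)ccc1O[Si](C(C)C)(C(C)C)C(C)C
A1 | alternative 1 | methyl (2S,3R)-7-methoxy-2-[3-methoxy-4-(triisopropylsilyloxy)phenyl]-3-[(triisopropylsilyloxy)methyl]-2,3-dihydrobenzofuran-5-carboxylate | COc1cc([C@H]2Oc3c(OC)cc(C(=O)OC)cc3[C@@H]2CO[Si](C(C)C)(C(C)C)C(C)C)ccc1O[Si](C(C)C)(C(C)C)C(C)C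
A2 | alternative 1 | (4R,5S)-5-[3-methoxy-4-(triisopropylsilyloxy)phenyl]-4-[(triisopropylsilyloxy)methyl]dihydrofuran-2(3H)-one | COc1cc([C@H]2OC(=O)C[C@@H]2CO[Si](C(C)C)(C(C)C)C(C)C)ccc1O[Si](C(C)C)(C(C)C)C(C)C
A3 | alternative 1 | (4R,5S)-5-[3-methoxy-4-(triisopropylsilyloxy)phenyl]-4-[(triisopropylsilyloxy)methyl]-2-(trimethylsilyloxy)-4,5-dihydrofuran | COc1cc([C@H]2OC(O[Si](C)(C)C)=C[C@@H]2CO[Si](C(C)C)(C(C)C)C(C)C)ccc1O[Si](C(C)C)(C(C)C)C(C)C
A4 | alternative 1 | methyl 3-methoxy-2-oxo-2H-pyran-5-carboxylate | COC(=O)C1=COC(=O)C(OC)=C1
A5 | alternative 2 | (2S,3R)-5-bromo-7-methoxy-2-[3-methoxy-4-(triisopropylsilyloxy)phenyl]-3-(nitromethyl)-2,3-dihydrobenzofuran | COc1cc([C@H]2Oc3c(OC)cc(Br)cc3[C@@H]2C[N+](=O)[O-])ccc1O[Si](C(C)C)(C(C)C)C(C)C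
A6 | alternative 2 | (E)-4-bromo-2-methoxy-6-(2-nitrovinyl)phenol | COc1cc(Br)cc(/C=C/[N+](=O)[O-])c1O
A7 | alternative 2 | trans-1-[3-methoxy-4-(triisopropylsilyloxy)benzyl]-2,5-dimethylthiolanium triflate (one enantiomer, the thiolane drawn without its configuration) | CC1CCC(C)[S+]1Cc1ccc(O[Si](C(C)C)(C(C)C)C(C)C)c(OC)c1.[O-]S(=O)(=O)C(F)(F)F
A8 | alternative 3 | methyl (2S,3S)-5-bromo-7-methoxy-2-(3-methoxy-4-pivaloyloxyphenyl)-2,3-dihydrobenzofuran-3-carboxylate | COc1cc([C@H]2Oc3c(OC)cc(Br)cc3[C@@H]2C(=O)OC)ccc1OC(=O)C(C)(C)C
A9 | alternative 3 | (2S)-6-bromo-8-methoxy-2-(3-methoxy-4-pivaloyloxyphenyl)chroman-4-one | COc1cc([C@@H]2CC(=O)c3cc(Br)cc(OC)c3O2)ccc1OC(=O)C(C)(C)C
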